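An equiv of coupling partner can be spent once, so I kept a ledger in fractions of the charge and followed the fraction left rather than the fraction made.

| flask | starting material | coupling partner | second substrate | third substrate | remark | time |
|---|---|---|---|---|---|---|
| theta | 0.40 M | 2 equiv | 0.50 equiv | 2 equiv | the very flask that is asked about, followed so far |  |
| epsilon | 0.40 M | 3 equiv | 0.50 equiv | 2 equiv | run made earlier |  |
| flask | 0.40 M | 2.00 equiv | 0.500 equiv | 2.00 equiv |  | 8.0 d |

| run | time / h | target / % | starting material / % |
|---|---|---|---|
| theta | 12.0 | 70.1 | 30.8 |
| theta | 30.0 | 76.7 | 22.4 |
| theta | 72.0 | 78.6 | 19.7 |
| theta | 144 | 79.5 | 22.1 |
| epsilon | 4.00 | 66.3 | 31.6 |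
| epsilon | 8.00 | 83.9 | 17.4 |
| epsilon | 12.0 | 89.0 | 10.4 |
| epsilon | 15.0 | 91.6 | 7.3 |

(standard deviation of a reading: 1 percentage point)

- Thursday's: change nothing and wait 15 d more
- Monday's: at 8.0 d take out 90% of the target then present, then wait 15 d
- Wednesday's: at 8.0 d add coupling partner, 100% of the amount charged, then wait 15 d
- Sunday's: at 8.0 d add starting material, 50.0% of the amount charged, then wait 15 d

- target taken out counts as made
- additions bring no volume worth counting

- target, in percent of the starting material first charged, at 8.0 d
- the remedy with the largest gain of target, or "none" below 2 percentage points (Thursday's / Monday's / Wednesday's / Sunday's / none)
- target present, with what was taken out counted in, in percent of the starting material first charged, after Monday's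
- target present, with what was taken out counted in, in percent of the starting material first charged, after Wednesday's

In theta the target had levelled off, yet in epsilon, with more partner, it had already passed that level at its last reading. I therefore read the stall as lack of partner, the limiting reagent, and not as equilibrium.

For the target at 8.0 d, my floor was the lower late reading, 78.6%, since target and starting material summed to about the charge and nothing suggested target was being lost. For the ceiling, I let the fraction left keep shrinking at its pace between the last two readings:

ceiling = 80.1%

The last two theta readings of target averaged 79.0%, so I took 21.0% of the starting material as unreacted. Supposing the second substrate took its full 0.500 equiv, the third substrate took the rest: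

third substrate's share = 0.710 equiv, so its fraction left = 64.5%

I supposed that each substrate is used at a pace proportional to its own amount and to the same partner, and then the logarithms of their fractions left keep a fixed ratio, the selectivity factor:

S = 3.57

For Wednesday's, the substrates still unreacted needed 1.50 equiv of partner, whichever way the split had gone, and the addition gave 2.00 equiv, a surplus of 0.500 equiv. At epsilon's last pace the fraction left halved every 5.88 h, which makes 61.2 halvings in 15 d, so I estimated the target after Wednesday's at the full charge. The other remedies added no partner, so I left them at 79.0%.

The forecast put the target at 79.5%, inside my bracket, chose Wednesday's, gave 80% after Monday's and 98.5% after Wednesday's, and said: “In theta, that leaves too little partner, so the reaction stops when it runs out.”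

The flask gave 78.8%, inside the bracket, then 78.8% after Monday's and 100% after Wednesday's, a gain of 21 percentage points.

    third substrate + coupling partner → third product (k = 0.00180 M⁻¹ min⁻¹)
    starting material + coupling partner → target (k = 0.00670 M⁻¹ min⁻¹)
    second substrate + coupling partner → second product (k = 0.0320 M⁻¹ min⁻¹)
    coupling partner → decomposition product (k = 5.50 × 10⁻⁵ min⁻¹)

Part of the shortfall lies in the third substrate's step: with that step struck out, target at 8.0 d rose from 78.8% to >99.9%, and the gain brought by Wednesday's fell from 21 points to 0 points. With 3.57, this flask's unreacted starting material implied 64.8% of third substrate left, and 66% stood there. The neighbour charged with 0.800 equiv of partner kept 74.1% of its starting material, which implied 91.9% of third substrate, and it held 92.3%.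

The runs are calculated from invented constants; scatter was added.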